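The route rests on cutting the C6'–CH2 bond between ring A (the acyl resorcinol ring, primed numbers) and its 3-oxopentyl chain. The feature exploited is that the ketone carbon sits exactly three atoms from C6', on a chain with no other function, so it maps onto pent-1-en-3-ol. A Heck arylation at C6' forms the aryl–CH2 bond and, by double-bond migration onto the carbinol carbon, delivers the ethyl ketone in the same operation. The precursor is the complete, fully benzylated depside (ring A ester-bonded to O4 of olivetolate ring B) with bromine at C6', so no ketone is present when the acid is activated.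

Key step: step 6

Remark: the target has no stereocentre, and the racemic allylic alcohol suffices because its carbinol carbon becomes the ketone carbon. The chelated 2-hydroxyl of ring B is benzylated only after the depside bond is made, so no temporary group on O4 is needed.

Step 1
Reactants: 1 1,3-bis(benzyloxy)-5-bromobenzene
Product: 3 2,4-bis(benzyloxy)-6-bromobenzaldehyde, via iminium chloride 2 (not isolated)
Conditions: POCl3, DMF, 0 °C → 80 °C; then H2O, 0 °C → rt
Reagents that add atoms: N,N-dimethylformamide (CN(C)C=O); water (O)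
Why: Vilsmeier–Haack formylation: the chloroiminium ion formed from DMF and POCl3 attacks a ring carbon activated ortho and para by the two benzyloxy groups, the carbon next to bromine being preferred over the one flanked by both ethers (as known for the dimethyl ether analogue), and water then hydrolyses iminium salt 2 to the aldehyde; no stereocentre arises.

Step 2
Reactants: 3 2,4-bis(benzyloxy)-6-bromobenzaldehyde
Product: 4 2,4-bis(benzyloxy)-6-bromobenzoic acid
Conditions: NaClO2, NaH2PO4, 2-methylbut-2-ene, tBuOH/THF/H2O, rt
Reagents that add atoms: sodium chlorite, NaClO2 ([Na+].[O-]Cl=O)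
Why: Pinnick (Lindgren) oxidation takes hindered, electron-rich aryl aldehydes to the acids at room temperature without touching benzyl ethers or the aryl bromide, the alkene trapping hypochlorous acid before it can chlorinate the ring.

Step 3
Reactants: 5 olivetolic acid (2,4-dihydroxy-6-pentylbenzoic acid)
Product: 6 benzyl 2,4-dihydroxy-6-pentylbenzoate
Conditions: BnBr (1.05 equiv), KHCO3, DMF, rt
Reagents that add atoms: benzyl bromide (BrCc1ccccc1)
Why: Carboxylate O-alkylation (SN2 esterification): KHCO3 ionises only the carboxylic acid, so the phenols stay free, and the mild temperature avoids decarboxylation of the β-resorcylic acid.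

Step 4
Reactants: 4 2,4-bis(benzyloxy)-6-bromobenzoic acid; 6 benzyl 2,4-dihydroxy-6-pentylbenzoate
Product: 8 benzyl 4-{[2,4-bis(benzyloxy)-6-bromobenzoyl]oxy}-2-hydroxy-6-pentylbenzoate, via acid chloride 7 (not isolated)
Conditions: (COCl)2, DMF (cat.), CH2Cl2, 0 °C → rt, evaporate; then 6, Et3N, DMAP (cat.), CH2Cl2, 0 °C → rt
Reagents that add atoms: none
Why: Acid chloride formation followed by DMAP-catalysed phenol acylation (nucleophilic acyl substitution): the 4-hydroxyl of 6 is free and the more acidic one, whereas the 2-hydroxyl is tied up in a hydrogen bond to the ester carbonyl and shielded by it, so the hindered acid chloride should esterify O4 only, as is usual in depside synthesis.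

Step 5
Reactants: 8 benzyl 4-{[2,4-bis(benzyloxy)-6-bromobenzoyl]oxy}-2-hydroxy-6-pentylbenzoate
Product: 9 benzyl 2-(benzyloxy)-4-{[2,4-bis(benzyloxy)-6-bromobenzoyl]oxy}-6-pentylbenzoate
Conditions: BnBr, K2CO3, DMF (anhydrous), rt → 40 °C
Reagents that add atoms: benzyl bromide (BrCc1ccccc1)
Why: Williamson ether synthesis on the remaining chelated phenol under anhydrous carbonate at low temperature, which should leave the hindered aryl ester alone; the capping keeps phenoxide out of the palladium step and lets one hydrogenolysis finish the synthesis.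

Step 6
Reactants: 9 benzyl 2-(benzyloxy)-4-{[2,4-bis(benzyloxy)-6-bromobenzoyl]oxy}-6-pentylbenzoate; 10 racemic pent-1-en-3-ol
Product: 12 benzyl 2-(benzyloxy)-4-{[2,4-bis(benzyloxy)-6-(3-oxopentyl)benzoyl]oxy}-6-pentylbenzoate, via enol 11 (not isolated)
Conditions: Pd(OAc)2 (5 mol %), P(tBu)3·HBF4 (10 mol %), Cy2NMe, 10 (3 equiv), 1,4-dioxane, 80 °C
Reagents that add atoms: none
Why: Mizoroki–Heck arylation of a secondary allylic alcohol in its β-aryl ketone variant: zerovalent palladium generated from Pd(OAc)2 and the bulky phosphine inserts into the C6'–Br bond, the arylpalladium bromide adds syn across the terminal alkene of 10 with the aryl group going to the unsubstituted CH2, and syn β-hydride elimination of the carbinol hydrogen gives enol 11, which tautomerises to the ethyl ketone while the amine returns the palladium hydride to the zerovalent state. No ring is closed and no stereocentre is formed, since the carbinol centre of racemic 10 becomes the carbonyl carbon. Two selectivities are needed: terminal arylation, secured by the monosubstituted, electronically unbiased alkene and the bulky arylpalladium unit, and elimination toward C–OH instead of the benzylic CH2, secured by hydroxyl coordination, the weaker C–H bond next to oxygen and the irreversible tautomerisation to the ketone (any styrenyl alcohol can re-enter by hydride re-addition). Oxidative addition is helped by the ortho acyl group and should be chemoselective for C–Br over the benzylic and aryl C–O bonds. The hindered, non-nucleophilic amine should neither cleave the aryl ester nor enolise the new ketone, so Claisen-type closure onto the depside carbonyl to an indanone is not expected.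

Step 7
Reactants: 12 benzyl 2-(benzyloxy)-4-{[2,4-bis(benzyloxy)-6-(3-oxopentyl)benzoyl]oxy}-6-pentylbenzoate
Product: 13 4-{[2,4-dihydroxy-6-(3-oxopentyl)benzoyl]oxy}-2-hydroxy-6-pentylbenzoic acid (CNP0311703.0)
Conditions: H2 (1 atm), 10% Pd/C, EtOAc, rt
Reagents that add atoms: none
Why: Heterogeneous hydrogenolysis of benzylic C–O bonds should remove the three benzyl ethers and the benzyl ester at room temperature and ambient pressure, conditions under which the dialkyl ketone, the aryl ester and the free salicylic-type acid should persist (no heating, hence no decarboxylation).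

Compound list
1 | 1,3-bis(benzyloxy)-5-bromobenzene | Brc1cc(OCc2ccccc2)cc(OCc2ccccc2)c1 | starting material
2 | N-{[2,4-bis(benzyloxy)-6-bromophenyl]methylidene}-N-methylmethanaminium chloride | C[N+](C)=Cc1c(Br)cc(OCc2ccccc2)cc1OCc1ccccc1.[Cl-] | intermediate
3 | 2,4-bis(benzyloxy)-6-bromobenzaldehyde | O=Cc1c(Br)cc(OCc2ccccc2)cc1OCc1ccccc1 | intermediate
4 | 2,4-bis(benzyloxy)-6-bromobenzoic acid | OC(=O)c1c(Br)cc(OCc2ccccc2)cc1OCc1ccccc1 | intermediate
5 | olivetolic acid (2,4-dihydroxy-6-pentylbenzoic acid) | CCCCCc1cc(O)cc(O)c1C(=O)O | starting material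
6 | benzyl 2,4-dihydroxy-6-pentylbenzoate | CCCCCc1cc(O)cc(O)c1C(=O)OCc1ccccc1 | intermediate
7 | 2,4-bis(benzyloxy)-6-bromobenzoyl chloride | ClC(=O)c1c(Br)cc(OCc2ccccc2)cc1OCc1ccccc1 | intermediate
8 | benzyl 4-{[2,4-bis(benzyloxy)-6-bromobenzoyl]oxy}-2-hydroxy-6-pentylbenzoate | CCCCCc1cc(OC(=O)c2c(Br)cc(OCc3ccccc3)cc2OCc2ccccc2)cc(O)c1C(=O)OCc1ccccc1 | intermediate
9 | benzyl 2-(benzyloxy)-4-{[2,4-bis(benzyloxy)-6-bromobenzoyl]oxy}-6-pentylbenzoate | CCCCCc1cc(OC(=O)c2c(Br)cc(OCc3ccccc3)cc2OCc2ccccc2)cc(OCc2ccccc2)c1C(=O)OCc1ccccc1 | intermediate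
10 | racemic pent-1-en-3-ol | C=CC(O)CC | starting material
11 | benzyl 2-(benzyloxy)-4-{[2,4-bis(benzyloxy)-6-(3-hydroxypent-2-en-1-yl)benzoyl]oxy}-6-pentylbenzoate (enol, double-bond geometry not fixed, either isomer tautomerises to 12) | CCCCCc1cc(OC(=O)c2c(OCc3ccccc3)cc(OCc3ccccc3)cc2CC=C(O)CC)cc(OCc2ccccc2)c1C(=O)OCc1ccccc1 | intermediate
12 | benzyl 2-(benzyloxy)-4-{[2,4-bis(benzyloxy)-6-(3-oxopentyl)benzoyl]oxy}-6-pentylbenzoate | CCCCCc1cc(OC(=O)c2c(OCc3ccccc3)cc(OCc3ccccc3)cc2CCC(=O)CC)cc(OCc2ccccc2)c1C(=O)OCc1ccccc1 | intermediate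
13 | 4-{[2,4-dihydroxy-6-(3-oxopentyl)benzoyl]oxy}-2-hydroxy-6-pentylbenzoic acid | CCCCCc1cc(OC(=O)c2c(O)cc(O)cc2CCC(=O)CC)cc(O)c1C(=O)O | target

Total step count: 7. Longest linear sequence: 6 steps (1 → 3 → 4 → 8 → 9 → 12 → 13); the ring B branch (5 → 6) joins at step 4.

Steps most likely to fail

Step 6 (Heck arylation). Three processes may intrude. β-Hydride elimination may run toward the benzylic hydrogens and leave aryl-substituted allylic alcohol in the product. Oxidative addition next to the bulky aryl ester may be slow enough for hydrodebromination to compete. The arylpalladium may attack ring B in an intramolecular direct arylation. Fallback: from 9, a Heck reaction with pent-1-en-3-one (Pd(OAc)2, P(o-tol)3, Et3N, DMF, 90 °C) can eliminate in one direction only. It should give the conjugated enone benzyl 2-(benzyloxy)-4-({2,4-bis(benzyloxy)-6-[(1E)-3-oxopent-1-en-1-yl]benzoyl}oxy)-6-pentylbenzoate F1. Hydrogenation of F1 over 10% Pd/C in EtOAc should saturate the C=C bond and remove the four benzyl groups in one operation, so the fallback rejoins the route at 13.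

Step 4 (depside bond). Acylation by the doubly ortho-substituted acid chloride may be sluggish, and forcing it may erode the preference for the free 4-hydroxyl over the chelated 2-hydroxyl, giving mixtures or diacylation. Fallback: from 6, selective silylation of the unchelated phenol (TIPSCl, imidazole, DMF) should give benzyl 2-hydroxy-6-pentyl-4-[(triisopropylsilyl)oxy]benzoate F2. Benzylation (BnBr, K2CO3, acetone, reflux) should give benzyl 2-(benzyloxy)-6-pentyl-4-[(triisopropylsilyl)oxy]benzoate F3. Buffered desilylation (TBAF, AcOH, THF, 0 °C) should give benzyl 2-(benzyloxy)-4-hydroxy-6-pentylbenzoate F4. With a single phenol present, F4 can be acylated with acid chloride 7 under forcing conditions (Et3N, stoichiometric DMAP, CH2Cl2, reflux) to give 9 directly, bypassing 8 and step 5.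

Step 5 (capping of the chelated phenol). Alkylation of the hydrogen-bonded phenol may be slow, and phenoxide or carbonate held warm for long may exchange or cleave the aryl ester of the depside. Fallback: the capping is omitted. From 8, the Heck conditions of step 6 (hindered amine base, which tolerates a chelated phenol) should give benzyl 4-{[2,4-bis(benzyloxy)-6-(3-oxopentyl)benzoyl]oxy}-2-hydroxy-6-pentylbenzoate F5. Hydrogenolysis of its three benzyl groups (H2, 10% Pd/C, EtOAc, rt) rejoins the route at 13.

Further compounds
F1 | step 6 | benzyl 2-(benzyloxy)-4-({2,4-bis(benzyloxy)-6-[(1E)-3-oxopent-1-en-1-yl]benzoyl}oxy)-6-pentylbenzoate | CCCCCc1cc(OC(=O)c2c(OCc3ccccc3)cc(OCc3ccccc3)cc2/C=C/C(=O)CC)cc(OCc2ccccc2)c1C(=O)OCc1ccccc1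
F2 | step 4 | benzyl 2-hydroxy-6-pentyl-4-[(triisopropylsilyl)oxy]benzoate | CCCCCc1cc(O[Si](C(C)C)(C(C)C)C(C)C)cc(O)c1C(=O)OCc1ccccc1
F3 | step 4 | benzyl 2-(benzyloxy)-6-pentyl-4-[(triisopropylsilyl)oxy]benzoate | CCCCCc1cc(O[Si](C(C)C)(C(C)C)C(C)C)cc(OCc2ccccc2)c1C(=O)OCc1ccccc1
F4 | step 4 | benzyl 2-(benzyloxy)-4-hydroxy-6-pentylbenzoate | CCCCCc1cc(O)cc(OCc2ccccc2)c1C(=O)OCc1ccccc1
F5 | step 5 | benzyl 4-{[2,4-bis(benzyloxy)-6-(3-oxopentyl)benzoyl]oxy}-2-hydroxy-6-pentylbenzoate | CCCCCc1cc(OC(=O)c2c(OCc3ccccc3)cc(OCc3ccccc3)cc2CCC(=O)CC)cc(O)c1C(=O)OCc1ccccc1
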